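**Retrosynthetic overview**
1. The C-7 hydroxyl comes from late allylic oxidation of the 8(17)-ene. The two acetates come from a 15,19-diol, which is made by one hydride reduction of a C-19 methyl ester and a C-15 pivalate.
2. Ring A comes from a one-carbon ring expansion (1,2-acyl shift) of a trans-hydrindan-2-one iodomethyl β-keto ester. The same flask also sets the C-4 quaternary centre (MeI) and the 2α-alcohol.
3. The five-membered ring comes from Dieckmann closure of two trans acetate arms on C-5 and C-10 of ring B.
4. The Z side chain comes from a B-alkyl Suzuki coupling at C-12/C-13. The quaternary C-10 comes from a Mukaiyama-Michael addition anti to the C-5 arm.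
5. Ring B comes from an organocatalytic Michael/aldol annulation of two small carbonyl compounds. Ring order: B first, then the five-membered ring, then its expansion to ring A.

Assumption: labdane numbering (C-1 to C-20) is used for all intermediates, with α meaning the face of H-5 and β the face of the C-20 methyl group.

**Step 1**
Reactants: 1 methyl 4-oxobutanoate; 2 but-3-en-2-one
Product: 4 methyl 2-[(1S)-4-oxocyclohex-2-en-1-yl]acetate, via keto aldehyde 3 (not isolated)
Conditions: (S)-2-[methoxy(diphenyl)methyl]pyrrolidine (5 mol %), ethyl 3,4-dihydroxybenzoate (20 mol %), neat, 4 °C; then dibenzylammonium trifluoroacetate (20 mol %), toluene, 60 °C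
Reagents that add atoms: none
Why: Enamine-catalysed Michael addition to the vinyl ketone, in which the bulky group of the (S)-pyrrolidine shields one enamine face and sets C-5 as S, is followed by intramolecular aldol condensation of the methyl ketone onto the aldehyde (organocatalytic Robinson-type annulation).

**Step 2**
Reactants: 4 methyl 2-[(1S)-4-oxocyclohex-2-en-1-yl]acetate
Product: 6 methyl 2-[(1S)-2-methyl-4-oxocyclohex-2-en-1-yl]acetate, via trimethylsilyl enol ether 5 (not isolated)
Conditions: Me2CuLi, Me3SiCl, Et2O/THF, −78 °C; then Pd(OAc)2 (10 mol %), O2 (1 atm), DMSO, 25 °C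
Reagents that add atoms: lithium dimethylcuprate [Li+].C[Cu-]C; chlorotrimethylsilane C[Si](C)(C)Cl (its silyl group stays only in 5)
Why: Gilman cuprate 1,4-addition trapped as the silyl enol ether, then Saegusa-Ito dehydrogenation, puts the C-20 methyl group on the enone β-carbon, erasing the transient C-10 centre and leaving C-5 untouched.

**Step 3**
Reactants: 7 methyl acetate; 6 methyl 2-[(1S)-2-methyl-4-oxocyclohex-2-en-1-yl]acetate
Product: 9 (1S,2S)-diester silyl enol ether with the quaternary C-10, via silyl ketene acetal 8 (not isolated)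
Conditions: 7, LiN(iPr)2, THF, −78 °C, then tBuMe2SiCl, DMPU; pentane filtration; then 6, LiClO4 (1 M in Et2O), 25 °C
Reagents that add atoms: tert-butyldimethylsilyl chloride CC(C)(C)[Si](C)(C)Cl
Why: In this Mukaiyama-Michael addition the small ketene acetal adds to the hindered β,β-disubstituted enone in ethereal LiClO4 anti to the C-5 arm, which sets C-10 (new arm trans to the old one, methyl β), and silyl transfer stores the enolate regiochemistry as the C-8/C-9 silyl enol ether.

**Step 4**
Reactants: 9 (1S,2S)-diester silyl enol ether; 10 ethynyl(trimethyl)silane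
Product: 11 α-vinyl keto diester (C-9 epimers)
Conditions: GaCl3 (3.5 equiv), 10, methylcyclohexane/CH2Cl2, 25 °C; then THF, cold 3 M H2SO4
Reagents that add atoms: none
Why: In this α-ethenylation of a silyl enol ether the gallium enolate formed by Si/Ga exchange carbogallates the silylalkyne only at C-9, and protonolysis removes Ga and Si to leave the vinyl group (C-11, C-12), with the C-9 configuration corrected in steps 6 and 7.

**Step 5**
Reactants: 12 but-2-yn-1-ol
Product: 14 (2Z)-3-iodobut-2-en-1-yl pivalate, via Z-iodo alcohol 13 (not isolated)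
Conditions: NaAlH2(OCH2CH2OCH3)2, Et2O, 0 to 25 °C; I2, THF, −78 °C; crude alcohol, tBuCOCl, pyridine, DMAP (cat.), CH2Cl2, 0 °C
Reagents that add atoms: iodine II; pivaloyl chloride CC(C)(C)C(Cl)=O
Why: Alkoxide-directed trans-hydroalumination places aluminium on C-3, iodinolysis with retention gives only the Z vinyl iodide, and acylation masks the alcohol with an ester that has no α-hydrogen.

**Step 6**
Reactants: 11 α-vinyl keto diester; 14 (2Z)-3-iodobut-2-en-1-yl pivalate
Product: 16 (1S,2S,3R)-keto diester carrying the Z side chain as its pivalate, via B-alkyl-9-BBN adduct 15 (not isolated)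
Conditions: 9-BBN-H (1.1 equiv), THF, 0 to 25 °C; then 14, Pd(dppf)Cl2 (5 mol %), AsPh3, Cs2CO3, DMF/H2O, 25 °C
Reagents that add atoms: 9-borabicyclo[3.3.1]nonane B1C2CCCC1CCC2 (its boron stays only in 15)
Why: In this B-alkyl Suzuki-Miyaura coupling the monosubstituted alkene is hydroborated faster than the hindered ketone is reduced, the sp3-sp2 coupling keeps the Z geometry, and the carbonate base equilibrates C-9 to the equatorial 9β chain.

**Step 7**
Reactants: 16 (1S,2S,3R)-keto diester
Product: 17 (1S,2S,3S)-methylene diester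
Conditions: Ph3PCH3Br, KOtBu, THF, 0 to 25 °C
Reagents that add atoms: methyltriphenylphosphonium bromide C[P+](c1ccccc1)(c1ccccc1)c1ccccc1.[Br-]
Why: Wittig methylenation of the only ketone installs C-17, as is routine for 8-oxo labdane precursors, and freezes the equatorial C-9 configuration.

**Step 8**
Reactants: 17 (1S,2S,3S)-methylene diester
Product: 19 iodomethyl β-keto ester of the trans-hydrindan-2-one, via potassium enolate 18 (not isolated)
Conditions: KN(SiMe3)2 (1.1 equiv), THF, −78 to 0 °C; then CH2I2 (6 equiv), DMPU, 25 °C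
Reagents that add atoms: diiodomethane ICI
Why: In this Dieckmann condensation the less hindered C-4 methylene is deprotonated and attacks the ester of the neopentyl arm, the trans-diequatorial arms give the trans ring fusion, and the enolate is C-alkylated by CH2I2 from the α face in the usual preparation of Dowd-Beckwith substrates (this C-4 centre is erased in step 9).

**Step 9**
Reactants: 19 iodomethyl β-keto ester
Product: 22 methyl 2α-hydroxy-15-pivaloyloxylabda-8(17),13Z-dien-19-oate, via samarium ester enolate 20 (not isolated), via 2-oxo ester 21 (not isolated)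
Conditions: SmI2 (2.1 equiv), HMPA, THF, −78 °C; MeI (3 equiv), −78 to 0 °C, then Ar purge; SmI2 (5 equiv), H2O, 0 °C
Reagents that add atoms: iodomethane CI; samarium diiodide I[Sm]I (its samarium stays only in 20)
Why: Proposed new method: this is a reductive radical-polar crossover form of the Dowd-Beckwith ring expansion in which divalent samarium cleaves the C-I bond, the C-3 radical (or its organosamarium) closes 3-exo onto the C-2 carbonyl, and the cyclopropyloxy intermediate breaks the old C-2/C-4 bond (net 1,2-acyl shift, five- to six-membered ring, release of trans-hydrindanone strain) to give the ester-stabilised C-4 radical; a second electron then makes a trivalent samarium ester enolate that is not protonated as in the known tin hydride or SmI2 variants but is C-methylated by MeI from the open α face (the β face is blocked by the axial C-20 methyl, so CO2Me ends axial and CH3 equatorial), after which the known SmI2/H2O ketone reduction gives the thermodynamic equatorial 2α-alcohol; the closest known reaction types are the Dowd-Beckwith ring expansion and the trapping of samarium enolates by electrophiles.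

**Step 10**
Reactants: 22 methyl 2α-hydroxy-15-pivaloyloxylabda-8(17),13Z-dien-19-oate
Product: 23 2α-triethylsilyl ether of 22
Conditions: Et3SiCl, imidazole, CH2Cl2, 0 °C
Reagents that add atoms: chlorotriethylsilane CC[Si](Cl)(CC)CC
Why: Standard silylation of the only free hydroxyl ensures that later only the two primary alcohols are acetylated.

**Step 11**
Reactants: 23 2α-triethylsilyl ether
Product: 24 2α-triethylsilyloxylabda-8(17),13Z-diene-15,19-diol
Conditions: LiAlH4, THF, 0 to 40 °C
Reagents that add atoms: none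
Why: One hydride reduction converts the hindered axial methyl ester into the C-19 carbinol and cleaves the pivalate to the C-15 allylic alcohol, while alkenes and the silyl ether are inert.

**Step 12**
Reactants: 24 15,19-diol
Product: 25 15,19-diacetate of 24
Conditions: Ac2O, pyridine, DMAP (cat.), CH2Cl2, 25 °C
Reagents that add atoms: acetic anhydride CC(=O)OC(C)=O
Why: DMAP-catalysed acetylation has no selectivity problem here, because both free hydroxyls are the ones that carry acetate in the target.

**Step 13**
Reactants: 25 15,19-diacetate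
Product: 27 15,19-diacetoxylabda-8(17),13Z-diene-2α,7α-diol (target), via 7α-hydroxy silyl ether 26 (not isolated)
Conditions: SeO2 (0.3 equiv), tBuOOH, CH2Cl2, 0 to 25 °C; then AcOH/THF/H2O 3:1:1, 25 °C
Reagents that add atoms: selenium dioxide O=[Se]=O (delivers the C-7 oxygen; regenerated by tert-butyl hydroperoxide CC(C)(C)OO)
Why: In this Riley allylic oxidation the ene step removes the axial 7α-hydrogen of the 8(17)-ene and the [2,3] shift returns oxygen on the same α face to give the axial 7α-alcohol, the side-chain alkene is deactivated by its allylic acetate, and mild acid then removes the triethylsilyl group.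

**Compound list**
1 | methyl 4-oxobutanoate | COC(=O)CCC=O | starting material
2 | but-3-en-2-one | CC(=O)C=C | starting material
3 | methyl (3S)-3-formyl-6-oxoheptanoate | COC(=O)C[C@@H](C=O)CCC(C)=O | intermediate
4 | methyl 2-[(1S)-4-oxocyclohex-2-en-1-yl]acetate | COC(=O)C[C@H]1C=CC(=O)CC1 | intermediate
5 | methyl 2-[(1S,2S)-2-methyl-4-(trimethylsilyloxy)cyclohex-3-en-1-yl]acetate | COC(=O)C[C@@H]1CCC(O[Si](C)(C)C)=C[C@H]1C | intermediate
6 | methyl 2-[(1S)-2-methyl-4-oxocyclohex-2-en-1-yl]acetate | COC(=O)C[C@@H]1CCC(=O)C=C1C | intermediate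
7 | methyl acetate | COC(C)=O | starting material
8 | tert-butyl[(1-methoxyethenyl)oxy]dimethylsilane | C=C(OC)O[Si](C)(C)C(C)(C)C | intermediate
9 | methyl 2-[(1S,2S)-4-(tert-butyldimethylsilyloxy)-2-(2-methoxy-2-oxoethyl)-2-methylcyclohex-3-en-1-yl]acetate | COC(=O)C[C@@H]1CCC(O[Si](C)(C)C(C)(C)C)=C[C@@]1(C)CC(=O)OC | intermediate
10 | ethynyl(trimethyl)silane | C#C[Si](C)(C)C | starting material
11 | methyl 2-[(1S,2S)-3-ethenyl-2-(2-methoxy-2-oxoethyl)-2-methyl-4-oxocyclohexyl]acetate, epimers at ring C-3 (C-9) | COC(=O)C[C@@H]1CCC(=O)C(C=C)[C@@]1(C)CC(=O)OC | intermediate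
12 | but-2-yn-1-ol | CC#CCO | starting material
13 | (2Z)-3-iodobut-2-en-1-ol | C/C(I)=C/CO | intermediate
14 | (2Z)-3-iodobut-2-en-1-yl 2,2-dimethylpropanoate | C/C(I)=C/COC(=O)C(C)(C)C | intermediate
15 | B-alkyl-9-BBN adduct of 11 (boron on C-12) | COC(=O)C[C@@H]1CCC(=O)C(CCB2C3CCCC2CCC3)[C@@]1(C)CC(=O)OC | intermediate
16 | methyl 2-[(1S,2S,3R)-2-(2-methoxy-2-oxoethyl)-2-methyl-4-oxo-3-[(3Z)-3-methyl-5-(pivaloyloxy)pent-3-en-1-yl]cyclohexyl]acetate | O=C1CC[C@@H](CC(=O)OC)[C@](C)(CC(=O)OC)[C@H]1CC/C(C)=C\COC(=O)C(C)(C)C | intermediate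
17 | methyl 2-[(1S,2S,3S)-2-(2-methoxy-2-oxoethyl)-2-methyl-4-methylidene-3-[(3Z)-3-methyl-5-(pivaloyloxy)pent-3-en-1-yl]cyclohexyl]acetate | C=C1CC[C@@H](CC(=O)OC)[C@](C)(CC(=O)OC)[C@H]1CC/C(C)=C\COC(=O)C(C)(C)C | intermediate
18 | potassium enolate of the trans-hydrindan-2-one β-keto ester (five-membered ring C-1, C-2, C-4, C-5, C-10; 5α-H, 10β-CH3, 9β chain) | [K+].C=C1CC[C@H]2C(C(=O)OC)=C([O-])C[C@]2(C)[C@H]1CC/C(C)=C\COC(=O)C(C)(C)C | intermediate
19 | trans-hydrindan-2-one with 4α-CH2I, 4β-CO2Me, 5α-H, 10β-CH3, 8(17)-methylene and 9β (Z)-3-methyl-5-pivaloyloxypent-3-enyl chain | C=C1CC[C@H]2[C@@](CI)(C(=O)OC)C(=O)C[C@]2(C)[C@H]1CC/C(C)=C\COC(=O)C(C)(C)C | intermediate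
20 | ring-expanded trivalent samarium ester enolate (decalin, 2-oxo, C-4 enolate) | C=C1CC[C@H]2C(=C(OC)O[Sm](I)I)CC(=O)C[C@]2(C)[C@H]1CC/C(C)=C\COC(=O)C(C)(C)C | intermediate
21 | methyl 2-oxo-15-pivaloyloxylabda-8(17),13Z-dien-19-oate (4α-CH3, 4β-CO2Me) | C=C1CC[C@H]2[C@@](C)(C(=O)OC)CC(=O)C[C@]2(C)[C@H]1CC/C(C)=C\COC(=O)C(C)(C)C | intermediate
22 | methyl 2α-hydroxy-15-pivaloyloxylabda-8(17),13Z-dien-19-oate | C=C1CC[C@H]2[C@@](C)(C(=O)OC)C[C@H](O)C[C@]2(C)[C@H]1CC/C(C)=C\COC(=O)C(C)(C)C | intermediate
23 | methyl 15-pivaloyloxy-2α-triethylsilyloxylabda-8(17),13Z-dien-19-oate | C=C1CC[C@H]2[C@@](C)(C(=O)OC)C[C@H](O[Si](CC)(CC)CC)C[C@]2(C)[C@H]1CC/C(C)=C\COC(=O)C(C)(C)C | intermediate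
24 | 2α-triethylsilyloxylabda-8(17),13Z-diene-15,19-diol | C=C1CC[C@H]2[C@@](C)(CO)C[C@H](O[Si](CC)(CC)CC)C[C@]2(C)[C@H]1CC/C(C)=C\CO | intermediate
25 | 15,19-diacetoxy-2α-triethylsilyloxylabda-8(17),13Z-diene | C=C1CC[C@H]2[C@@](C)(COC(C)=O)C[C@H](O[Si](CC)(CC)CC)C[C@]2(C)[C@H]1CC/C(C)=C\COC(C)=O | intermediate
26 | 15,19-diacetoxy-2α-triethylsilyloxylabda-8(17),13Z-dien-7α-ol | C=C1[C@H](O)C[C@H]2[C@@](C)(COC(C)=O)C[C@H](O[Si](CC)(CC)CC)C[C@]2(C)[C@H]1CC/C(C)=C\COC(C)=O | intermediate
27 | 15,19-diacetoxylabda-8(17),13Z-diene-2α,7α-diol | C=C1[C@H](O)C[C@H]2[C@@](C)(COC(C)=O)C[C@H](O)C[C@]2(C)[C@H]1CC/C(C)=C\COC(C)=O | target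

**Total step count:** 13. **Longest linear sequence:** 12 (steps 1 to 4 and 6 to 13).

**Three steps most likely to fail**

Step 9 (the new cascade). The samarium enolate may be protonated, may pass its charge to the new ketone before MeI reacts, or leftover divalent samarium may methylate C-2 in a Barbier reaction. The fallback uses known chemistry, sets out from 19 and comes back at 22. The classical tin hydride Dowd-Beckwith expansion (Bu3SnH, AIBN, benzene, 80 °C) gives the ring-expanded keto ester without the C-4 methyl group F1. SmI2/H2O then reduces its ketone to the equatorial 2α-hydroxy ester F2. Double deprotonation with LiN(iPr)2 (2.2 equiv) followed by MeI (1.1 equiv) alkylates the ester enolate from the α face and gives 22.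

Step 4 (ethenylation). The two esters bind GaCl3, and the α-vinyl ketone can slip into conjugation during the acidic work-up. The fallback sets out from 9 and comes back at 11. MeLi cleaves the silyl enol ether to the regiodefined lithium enolate, and Michael addition to phenyl vinyl sulfoxide as a vinyl cation equivalent gives the 2-(phenylsulfinyl)ethyl ketone F3. Neutral thermolysis (toluene, NaHCO3, 110 °C) expels the sulfenic acid and gives 11.

Step 8 (one-pot Dieckmann/iodomethylation). C-alkylation of a hindered β-keto ester enolate with CH2I2 competes with O-alkylation and methylene bridging. The fallback sets out from 17 and comes back at 19. The Dieckmann reaction is quenched with acid to give the free β-keto ester F4. An aldol reaction with aqueous formaldehyde (KHCO3, THF) gives the 4α-hydroxymethyl β-keto ester F5. Appel iodination (I2, PPh3, imidazole, CH2Cl2) then gives 19.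

**Further compounds**
F1 | step 9 | methyl 2-oxo-15-pivaloyloxy-18-norlabda-8(17),13Z-dien-19-oate (C-4 epimers) | C=C1CC[C@H]2C(C(=O)OC)CC(=O)C[C@]2(C)[C@H]1CC/C(C)=C\COC(=O)C(C)(C)C
F2 | step 9 | methyl 2α-hydroxy-15-pivaloyloxy-18-norlabda-8(17),13Z-dien-19-oate (C-4 epimers) | C=C1CC[C@H]2C(C(=O)OC)C[C@H](O)C[C@]2(C)[C@H]1CC/C(C)=C\COC(=O)C(C)(C)C
F3 | step 4 | methyl 2-[(1S,2S)-2-(2-methoxy-2-oxoethyl)-2-methyl-4-oxo-3-[2-(phenylsulfinyl)ethyl]cyclohexyl]acetate | COC(=O)C[C@@H]1CCC(=O)C(CCS(=O)c2ccccc2)[C@@]1(C)CC(=O)OC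
F4 | step 8 | free trans-hydrindan-2-one β-keto ester (protonated form of 18) | C=C1CC[C@H]2C(C(=O)OC)C(=O)C[C@]2(C)[C@H]1CC/C(C)=C\COC(=O)C(C)(C)C
F5 | step 8 | 4α-hydroxymethyl analogue of 19 | C=C1CC[C@H]2[C@@](CO)(C(=O)OC)C(=O)C[C@]2(C)[C@H]1CC/C(C)=C\COC(=O)C(C)(C)C
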